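**Strategy.** The thirteen-carbon tether (C1'–C13') linking quinone rings A and B is disconnected at C7'–C8'. An odd chain cannot arise from direct coupling of two equal halves. Two identical C7 acyl arms can, however, be joined acyl carbon (C7') to α-carbon (C8') if the second arm's carboxyl carbon is then lost as CO2. Step 4 does this in one operation: Et3N converts two molecules of 7-(3,5-dimethoxy-4-methylphenyl)heptanoyl chloride into alkylketenes that dimerise to a 4-alkylidene β-lactone. Hydrolysis with decarboxylation, deoxygenation of the C7' ketone and unmasking of both 2,6-dimethoxytoluene rings to the hydroxyquinones finish the route.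

Key step: step 4

**Remarks on the chemistry**
- The target is achiral. Alkene 4 (Z/E) and bis-epoxide 15 (like/unlike) are carried as stereoisomer mixtures because their stereo elements are erased in the next step.
- β-Lactone 8 does contain one stereocentre (C3, racemic); it disappears in step 5.
- Monoalkylketenes made with Et3N normally dimerise to the 4-alkylidene β-lactone; the cyclobutane-1,3-dione mode is typical of disubstituted ketenes. A 2,4-dialkylcyclobutane-1,3-dione would in any case hydrolyse to the same ketone 10.
- Numbering: tether carbons are C1'–C13'. In each quinone ring C1 is the carbonyl between the methoxy carbon C2 and the tether carbon C6, C3 bears the methyl, C4 is the second carbonyl and C5 bears the hydroxyl of the target.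
- Each ring is demethylated only once (step 7), so para-oxidation gives the methoxyquinone directly and no re-methylation is needed.

**Route**

Step 1
Reactants: 1 3,5-dimethoxy-4-methylbenzaldehyde; 2 (5-carboxypentyl)triphenylphosphonium bromide
Product: 4 7-(3,5-dimethoxy-4-methylphenyl)hept-6-enoic acid (Z/E mixture), via carboxylate ylide 3 (not isolated)
Conditions: 2 (1.2 equiv), KOtBu (2.4 equiv), THF, 0 °C; then 1, 0 °C → rt; aq. HCl work-up
Reagents that add atoms: none
Why: Wittig olefination of the aromatic aldehyde by the non-stabilised carboxylate ylide should give the C7 styrenyl acid; the alkene geometry is irrelevant because the double bond is hydrogenated next.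

Step 2
Reactants: 4 7-(3,5-dimethoxy-4-methylphenyl)hept-6-enoic acid (Z/E mixture)
Product: 5 7-(3,5-dimethoxy-4-methylphenyl)heptanoic acid
Conditions: H2 (1 atm), 10% Pd on carbon, EtOAc, rt
Reagents that add atoms: none
Why: Heterogeneous catalytic hydrogenation saturates the styrene-type double bond of either isomer and leaves the aryl methyl ethers and the acid untouched.

Step 3
Reactants: 5 7-(3,5-dimethoxy-4-methylphenyl)heptanoic acid
Product: 6 7-(3,5-dimethoxy-4-methylphenyl)heptanoyl chloride
Conditions: (COCl)2 (1.5 equiv), DMF (cat.), CH2Cl2, 0 °C → rt; evaporate, use crude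
Reagents that add atoms: oxalyl chloride, ClC(=O)C(=O)Cl
Why: DMF-catalysed acid chloride formation gives only gaseous by-products, so the moisture-sensitive chloride needs no purification, and without a Lewis acid the electron-rich ring is not acylated.

Step 4
Reactants: 6 7-(3,5-dimethoxy-4-methylphenyl)heptanoyl chloride (two molecules)
Product: 8 (Z)-3-[5-(3,5-dimethoxy-4-methylphenyl)pentyl]-4-[6-(3,5-dimethoxy-4-methylphenyl)hexylidene]oxetan-2-one (racemic), via alkylketene 7 (not isolated)
Conditions: Et3N (1.2 equiv, slow addition), dry Et2O, 0 °C → rt, N2, 16 h; filter Et3NHCl, concentrate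
Reagents that add atoms: none
Why: Et3N removes HCl from 6 (through the acylammonium salt) to give monoalkylketene 7. Two molecules of 7 then unite head to tail: the nucleophilic α-carbon of one (tether C8') attacks the electrophilic central carbon of the other (tether C7'), and the oxygen of that second unit closes onto the acyl carbon of the first, either as an asynchronous [2+2] cycloaddition of C=C across C=O or stepwise through an ammonium enolate. The closest known reaction type is the tertiary-amine-mediated dimerisation of aldoketenes from fatty acid chlorides to alkylketene dimers. The oxetan-2-one ring is closed by the cycloaddition itself, which in the stepwise variant is a 4-exo-trig O-acylation that releases Et3N. The C3 stereocentre forms without control (racemic) and the alkylidene turns its chain away from C3 (Z); both elements disappear in step 5. The step needs lactone-mode (C=C/C=O) rather than cyclobutane-1,3-dione-mode (C=C/C=C) dimerisation and no oligomerisation: monosubstituted ketenes favour the lactone mode by themselves, dilution and exclusion of water curb trimers and anhydride, and since both monomers are identical and either dimer hydrolyses to the same ketone, no cross- or regio-selectivity question remains.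

Step 5
Reactants: 8 (Z)-3-[5-(3,5-dimethoxy-4-methylphenyl)pentyl]-4-[6-(3,5-dimethoxy-4-methylphenyl)hexylidene]oxetan-2-one (racemic)
Product: 10 1,13-bis(3,5-dimethoxy-4-methylphenyl)tridecan-7-one, via β-keto acid 9 (not isolated)
Conditions: KOH (3 equiv), THF/H2O, 65 °C; then aq. HCl to pH 1, 65 °C until CO2 evolution ends
Reagents that add atoms: none
Why: Saponification opens the enol lactone at its acyl carbon and the resulting β-keto acid decarboxylates through the usual cyclic transition state, the standard conversion of alkylketene dimers into symmetrical ketones; the oxygen delivered by hydroxide leaves in the CO2.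

Step 6
Reactants: 10 1,13-bis(3,5-dimethoxy-4-methylphenyl)tridecan-7-one
Product: 12 1,13-bis(3,5-dimethoxy-4-methylphenyl)tridecane, via hydrazone 11 (not isolated)
Conditions: N2H4·H2O (5 equiv), KOH (4 equiv), diethylene glycol, 130 °C; then distil off H2O, 195 °C
Reagents that add atoms: none
Why: Wolff–Kishner reduction (Huang-Minlon procedure) of an unhindered dialkyl ketone should proceed through the hydrazone with loss of N2; aryl methyl ethers tolerate it, and a stray O-demethylation would only anticipate step 7.

Step 7
Reactants: 12 1,13-bis(3,5-dimethoxy-4-methylphenyl)tridecane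
Product: 13 1,13-bis(3-hydroxy-5-methoxy-4-methylphenyl)tridecane
Conditions: NaSEt (8 equiv), DMF, 150 °C; then aq. HCl
Reagents that add atoms: none
Why: Thiolate SN2 O-demethylation cleaves one ether per ring and then stops, because the phenoxide formed makes the second aryloxide of that ring a much poorer leaving group; the two methoxy groups of a ring are equivalent, so only one product can form.

Step 8
Reactants: 13 1,13-bis(3-hydroxy-5-methoxy-4-methylphenyl)tridecane
Product: 14 1,13-bis(5-methoxy-4-methyl-3,6-dioxocyclohexa-1,4-dien-1-yl)tridecane (each ring a 2-methoxy-3-methyl-1,4-benzoquinone carrying the tether at C6)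
Conditions: (KSO3)2NO (5 equiv), aq. KH2PO4, acetone/THF, 0 °C → rt
Reagents that add atoms: potassium nitrosodisulfonate, [K+].[K+].[O]N(S(=O)(=O)[O-])S(=O)(=O)[O-]
Why: Teuber oxidation: the nitroxyl radical abstracts the phenolic hydrogen, a second equivalent couples at the unsubstituted para carbon (between the methoxy and tether carbons) and loss of HN(SO3K)2 should give the p-quinone, para attack being preferred whenever that position is free.

Step 9
Reactants: 14 1,13-bis(5-methoxy-4-methyl-3,6-dioxocyclohexa-1,4-dien-1-yl)tridecane
Product: 15 1,13-bis(3-methoxy-4-methyl-2,5-dioxo-7-oxabicyclo[4.1.0]hept-3-en-1-yl)tridecane (cis-fused oxiranes; like/unlike mixture)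
Conditions: 30% aq. H2O2 (5 equiv), Na2CO3 (1 equiv), THF/H2O, 0 °C
Reagents that add atoms: hydrogen peroxide, OO
Why: Weitz–Scheffer nucleophilic epoxidation: HOO− adds at the unsubstituted C5 of the C5=C6 enone, which is more electrophilic than the methoxy-bearing C2=C3 vinylogous ester, and the enolate closes the oxirane; ring fusion forces each epoxide to be cis, and the two remote units form independently, which is harmless because step 10 erases all four stereocentres.

Step 10
Reactants: 15 1,13-bis(3-methoxy-4-methyl-2,5-dioxo-7-oxabicyclo[4.1.0]hept-3-en-1-yl)tridecane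
Product: 16 1,13-bis(2-hydroxy-5-methoxy-4-methyl-3,6-dioxocyclohexa-1,4-dien-1-yl)tridecane (target)
Conditions: H2SO4 adsorbed on SiO2, CH2Cl2, rt
Reagents that add atoms: none
Why: Acid-mediated isomerisation of a quinone epoxide to a 2-hydroxyquinone, known for 2-alkyl-1,4-quinone epoxides: enolisation of the C4 carbonyl toward C5–H expels the protonated oxirane oxygen from C6, leaving that oxygen on C5 as the hydroxyl next to the tether carbon.

**Compound list**

1 | 3,5-dimethoxy-4-methylbenzaldehyde | COc1cc(C=O)cc(OC)c1C | starting material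
2 | (5-carboxypentyl)triphenylphosphonium bromide | OC(=O)CCCCC[P+](c1ccccc1)(c1ccccc1)c1ccccc1.[Br-] | starting material
3 | potassium 6-(triphenyl-λ5-phosphanylidene)hexanoate (carboxylate ylide, not isolated) | [K+].[O-]C(=O)CCCCC=P(c1ccccc1)(c1ccccc1)c1ccccc1 | intermediate
4 | 7-(3,5-dimethoxy-4-methylphenyl)hept-6-enoic acid (Z isomer drawn, accompanied by the E isomer) | OC(=O)CCCC/C=C\c1cc(OC)c(C)c(OC)c1 | intermediate
5 | 7-(3,5-dimethoxy-4-methylphenyl)heptanoic acid | OC(=O)CCCCCCc1cc(OC)c(C)c(OC)c1 | intermediate
6 | 7-(3,5-dimethoxy-4-methylphenyl)heptanoyl chloride | O=C(Cl)CCCCCCc1cc(OC)c(C)c(OC)c1 | intermediate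
7 | 7-(3,5-dimethoxy-4-methylphenyl)hept-1-en-1-one (alkylketene, not isolated) | O=C=CCCCCCc1cc(OC)c(C)c(OC)c1 | intermediate
8 | (Z)-3-[5-(3,5-dimethoxy-4-methylphenyl)pentyl]-4-[6-(3,5-dimethoxy-4-methylphenyl)hexylidene]oxetan-2-one (racemic at C3) | O=C1O/C(=C\CCCCCc2cc(OC)c(C)c(OC)c2)C1CCCCCc3cc(OC)c(C)c(OC)c3 | intermediate
9 | 9-(3,5-dimethoxy-4-methylphenyl)-2-[5-(3,5-dimethoxy-4-methylphenyl)pentyl]-3-oxononanoic acid (racemic, not isolated) | OC(=O)C(CCCCCc1cc(OC)c(C)c(OC)c1)C(=O)CCCCCCc1cc(OC)c(C)c(OC)c1 | intermediate
10 | 1,13-bis(3,5-dimethoxy-4-methylphenyl)tridecan-7-one | O=C(CCCCCCc1cc(OC)c(C)c(OC)c1)CCCCCCc1cc(OC)c(C)c(OC)c1 | intermediate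
11 | 1,13-bis(3,5-dimethoxy-4-methylphenyl)tridecan-7-one hydrazone (not isolated) | NN=C(CCCCCCc1cc(OC)c(C)c(OC)c1)CCCCCCc1cc(OC)c(C)c(OC)c1 | intermediate
12 | 1,13-bis(3,5-dimethoxy-4-methylphenyl)tridecane | COc1cc(CCCCCCCCCCCCCc2cc(OC)c(C)c(OC)c2)cc(OC)c1C | intermediate
13 | 1,13-bis(3-hydroxy-5-methoxy-4-methylphenyl)tridecane | COc1cc(CCCCCCCCCCCCCc2cc(O)c(C)c(OC)c2)cc(O)c1C | intermediate
14 | 1,13-bis(5-methoxy-4-methyl-3,6-dioxocyclohexa-1,4-dien-1-yl)tridecane | COC1=C(C)C(=O)C=C(CCCCCCCCCCCCCC2=CC(=O)C(C)=C(OC)C2=O)C1=O | intermediate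
15 | 1,13-bis(3-methoxy-4-methyl-2,5-dioxo-7-oxabicyclo[4.1.0]hept-3-en-1-yl)tridecane (cis-fused oxiranes; like isomer drawn, formed together with the unlike isomer) | COC1=C(C)C(=O)[C@H]2O[C@@]2(CCCCCCCCCCCCC[C@@]23O[C@@H]2C(=O)C(C)=C(OC)C3=O)C1=O | intermediate
16 | 1,13-bis(2-hydroxy-5-methoxy-4-methyl-3,6-dioxocyclohexa-1,4-dien-1-yl)tridecane | COC1=C(C)C(=O)C(O)=C(CCCCCCCCCCCCCC2=C(O)C(=O)C(C)=C(OC)C2=O)C1=O | target

**Step count and risks**

Total steps: 10. Longest linear sequence: 10 steps (1 → 16).

Steps most likely to fail:

1. Step 4. The ketene may be consumed by further oligomerisation (trimers, acylation of the dimer by unreacted acid chloride) or by traces of water (acid and anhydride), and the reactive enol lactone may open during isolation. The fallback sets out from 5 and comes back at 10. Esterification (MeOH, H2SO4 cat., reflux) would give methyl 7-(3,5-dimethoxy-4-methylphenyl)heptanoate F1. Claisen self-condensation (NaH, THF, reflux) forms the same C7'–C8' bond and would give methyl 9-(3,5-dimethoxy-4-methylphenyl)-2-[5-(3,5-dimethoxy-4-methylphenyl)pentyl]-3-oxononanoate F2. Saponification (aq. NaOH, MeOH) followed by acidification and warming should decarboxylate it to ketone 10.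

2. Step 8. The twofold oxidation may stall because the lipophilic bis-phenol meets the water-soluble radical salt poorly, while phenoxyl radical coupling or attack ortho to the hydroxyl consumes material. The fallback sets out from 12 and comes back at 14. NBS (2 equiv, MeCN, 0 °C, dark) should brominate each ring once at the position next to the tether (para to one methoxy; the two such positions are equivalent), giving 1,13-bis(2-bromo-3,5-dimethoxy-4-methylphenyl)tridecane F3. Pd-catalysed hydroxylation (Pd2(dba)3 as zerovalent palladium source, tBuXPhos, KOH, dioxane/H2O, 100 °C) would give 1,13-bis(2-hydroxy-3,5-dimethoxy-4-methylphenyl)tridecane F4. Oxidative demethylation of this p-methoxyphenol (PhI(OAc)2, MeCN/H2O, 0 °C) should give bis-quinone 14.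

3. Step 9. Hydroperoxide or hydroxide may instead attack the methoxy-bearing C2 by addition–elimination (loss of the methyl ether), or the base may cleave the epoxydione; any loss counts twice because both rings must react. The fallback sets out from 14 and comes back at 16, bypassing 15 and step 10. Thiele–Winter acetoxylation (Ac2O, H2SO4 cat., rt) places acetate at the only free ring carbon C5 and would give 1,13-bis(2,3,6-triacetoxy-5-methoxy-4-methylphenyl)tridecane F5. Methanolysis (HCl, MeOH, reflux) would give 1,13-bis(2,3,6-trihydroxy-5-methoxy-4-methylphenyl)tridecane F6, which is not isolated; air (or FeCl3) on work-up should oxidise it to target 16.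

**Further compounds**

F1 | step 4 | methyl 7-(3,5-dimethoxy-4-methylphenyl)heptanoate | COC(=O)CCCCCCc1cc(OC)c(C)c(OC)c1
F2 | step 4 | methyl 9-(3,5-dimethoxy-4-methylphenyl)-2-[5-(3,5-dimethoxy-4-methylphenyl)pentyl]-3-oxononanoate (racemic) | COC(=O)C(CCCCCc1cc(OC)c(C)c(OC)c1)C(=O)CCCCCCc1cc(OC)c(C)c(OC)c1
F3 | step 8 | 1,13-bis(2-bromo-3,5-dimethoxy-4-methylphenyl)tridecane | COc1cc(CCCCCCCCCCCCCc2cc(OC)c(C)c(OC)c2Br)c(Br)c(OC)c1C
F4 | step 8 | 1,13-bis(2-hydroxy-3,5-dimethoxy-4-methylphenyl)tridecane | COc1cc(CCCCCCCCCCCCCc2cc(OC)c(C)c(OC)c2O)c(O)c(OC)c1C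
F5 | step 9 | 1,13-bis(2,3,6-triacetoxy-5-methoxy-4-methylphenyl)tridecane | COc1c(C)c(OC(C)=O)c(OC(C)=O)c(CCCCCCCCCCCCCc2c(OC(C)=O)c(OC(C)=O)c(C)c(OC)c2OC(C)=O)c1OC(C)=O
F6 | step 9 | 1,13-bis(2,3,6-trihydroxy-5-methoxy-4-methylphenyl)tridecane (not isolated) | COc1c(C)c(O)c(O)c(CCCCCCCCCCCCCc2c(O)c(O)c(C)c(OC)c2O)c1O
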